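**Plan**

- **Cuts.** After removal of the C2 hydroxyl, ring D opens by a retro-Diels–Alder cut of C2–C4' and C14–C15', so both halves become one monomer, dehydrozaluzanin C. In the monomer, C10=C14 goes back to a ketone and the C3 oxygen is removed. Then O–C6 and C4–C5 are cut together, leaving a 2,5-disubstituted cyclohept-3-enone whose C7–C11 and C1–C2 bonds lead back to tropone.
- **Enabling feature.** In each guaianolide half the methylene C15=C4, the ring-fusion carbon C5 and the lactone carbon C6 stand in a row, and the C4–C5 bond (β) and the C6–O bond (α) are anti on ring B. This is the imprint of an anti addition across a cis C5=C6 double bond of a cycloheptene, by a terminal alkyne carbon tethered at C1 and the acrylic acid oxygen tethered at C7.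
- **Forward.** Ring B is bought as tropone. A 1,8-addition brings C2–C4/C15 and a 1,6-addition brings C11–C13. One gold-triggered event then closes ring A and lactone ring C. Methylenation at C10 and oxidation at C3 give the monomer, which is used twice: one portion is dehydrogenated and adds to the other to close ring D, and oxygen capture installs the C2 hydroxyl.
- **Stereochemistry.** C7 is set by catalysis. C1 follows by kinetic protonation, and C5 and C6 by tether and anti addition in the key step. C4' and C2 come from an endo cycloaddition on the convex face of the dienophile and oxygen capture on the α face of ring A.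

Key step: step 7

Remark: guaiane numbering (C1–C15, primed for the dienophile half) is used for all intermediates. Ring A is the cyclopentane, ring B the cycloheptane, ring C the lactone, ring D the spiro-linked cyclohexene.
Assumption: one enantiomer of ligand L1 is taken to deliver the alkenyl group to the face of C7 that gives the (5R) ketone; a calibration run settles the choice.
Assumption: the allylic oxidation of step 9 is taken to give the 3α-alcohol; this centre is removed in step 10.

Step 1
Reactants: 1 tropone; 2 (4-bromobut-1-yn-1-yl)trimethylsilane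
Product: 5 rac-2-[4-(trimethylsilyl)but-3-yn-1-yl]cyclohepta-3,5-dien-1-one, via Grignard reagent 3 (not isolated), via magnesium trienolate 4 (not isolated)
Conditions: 2, Mg, THF, rt; then 1, THF, −78 → 0 °C; aq NH4Cl
Reagents that add atoms: none
Why: Grignard reagents add to tropone in the 1,8-sense (attack at the carbon next to the carbonyl group, here C1), and protonation of the trienolate at C9 gives the 3,5-dienone, whose racemic centre is erased in step 2.

Step 2
Reactants: 5 rac-2-[4-(trimethylsilyl)but-3-yn-1-yl]cyclohepta-3,5-dien-1-one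
Product: 6 2-[4-(trimethylsilyl)but-3-yn-1-yl]cyclohepta-2,4-dien-1-one
Conditions: DBU (0.2 equiv), CH2Cl2, rt
Reagents that add atoms: none
Why: Base-catalysed prototropic isomerisation through the extended enolate moves both double bonds into conjugation with the ketone, and the 2-alkyl-2,4-dienone should be favoured because it carries the more substituted double bond.

Step 3
Reactants: 6 2-[4-(trimethylsilyl)but-3-yn-1-yl]cyclohepta-2,4-dien-1-one; 7 tert-butyldimethyl(prop-2-yn-1-yloxy)silane
Product: 10 (2R,5R)-5-{3-[(tert-butyldimethylsilyl)oxy]prop-1-en-2-yl}-2-[4-(trimethylsilyl)but-3-yn-1-yl]cyclohept-3-en-1-one (side chains cis), via alkenylalane 8 (not isolated), via aluminium dienolate 9 (not isolated)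
Conditions: 7, i-Bu2AlH, Ni(dppp)Cl2 (3 mol %), THF, 0 °C → rt; then Cu(OTf)2 (5 mol %), L1 = 1,1'-binaphthyl-2,2'-diyl N,N-bis(1-phenylethyl)phosphoramidite (10 mol %; axis opposite in descriptor to both phenylethyl centres; the enantiomer that furnishes the (5R) ketone), 6, Et2O, −40 °C; AcOH, THF, −78 °C
Reagents that add atoms: none
Why: Proposed new method: the chiral copper catalyst takes the alkenyl group from alane 8 (made by the known nickel-catalysed α-selective hydroalumination) and binds the dienone at its distal C6=C7 bond; because C1 carries a side chain, reductive elimination from the trivalent allylcopper species at C5 is slowed and the alkenyl group goes to C7 (1,6-addition), the ligand choosing the face and so setting C7; acetic acid then protonates dienolate 9 kinetically at C1 from the α face, anti to the C8 flap of the ring, which leaves both side chains β (the cis, diequatorial isomer) and the double bond at C5=C6; the closest known reaction types are the copper-catalysed enantioselective conjugate addition of alkenylalanes to cyclic enones and the copper-mediated 1,6-addition to cyclic 2,4-dienones followed by kinetic α-protonation.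

Step 4
Reactants: 10 (2R,5R)-5-{3-[(tert-butyldimethylsilyl)oxy]prop-1-en-2-yl}-2-[4-(trimethylsilyl)but-3-yn-1-yl]cyclohept-3-en-1-one
Product: 11 (2R,5R)-2-(but-3-yn-1-yl)-5-(3-hydroxyprop-1-en-2-yl)cyclohept-3-en-1-one
Conditions: Bu4NF, AcOH (1:1), THF, 0 °C → rt
Reagents that add atoms: none
Why: Fluoride-mediated desilylation frees the primary allylic alcohol and the terminal alkyne in one operation, and the acetic acid buffer should keep the β,γ-unsaturated ketone from epimerising at C1 or moving into conjugation.

Step 5
Reactants: 11 (2R,5R)-2-(but-3-yn-1-yl)-5-(3-hydroxyprop-1-en-2-yl)cyclohept-3-en-1-one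
Product: 12 2-[(1R,4R)-4-(but-3-yn-1-yl)-5-oxocyclohept-2-en-1-yl]prop-2-enal
Conditions: activated MnO2, CH2Cl2, rt
Reagents that add atoms: none
Why: Oxidation with MnO2 is selective for the allylic alcohol and neutral, so alkyne, ring alkene and the labile C1 centre should be untouched.

Step 6
Reactants: 12 2-[(1R,4R)-4-(but-3-yn-1-yl)-5-oxocyclohept-2-en-1-yl]prop-2-enal
Product: 13 2-[(1R,4R)-4-(but-3-yn-1-yl)-5-oxocyclohept-2-en-1-yl]prop-2-enoic acid
Conditions: NaClO2, NaH2PO4, 2-methylbut-2-ene, t-BuOH/H2O, 0 °C
Reagents that add atoms: sodium chlorite [Na+].[O-]Cl=O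
Why: The Pinnick oxidation turns 2-substituted acroleins into acrylic acids at about pH 4, and the alkene scavenger removes hypochlorous acid before it can reach the ring alkene.

Step 7
Reactants: 13 2-[(1R,4R)-4-(but-3-yn-1-yl)-5-oxocyclohept-2-en-1-yl]prop-2-enoic acid
Product: 14 10-oxo-14-norguaia-4(15),11(13)-dien-12,6α-olide (1αH,5αH,6βH,7αH; 3aS,6aR,9aR,9bS)
Conditions: [Au{P(t-Bu)2(biphenyl-2-yl)}(NCMe)]SbF6 (3 mol %), 4 Å MS, CH2Cl2, 0 °C → rt
Reagents that add atoms: none
Why: Proposed new method: the cationic monovalent gold centre binds the terminal alkyne C4≡C15, the cis C5=C6 bond of ring B attacks C4 to give a cyclopropyl gold carbene with positive charge building at C6, the carboxyl oxygen opens it at C6 from the rear, and protodeauration of the C15–Au bond leaves the C4=C15 methylene and frees the catalyst. The closest known reaction type is the gold- or platinum-catalysed 5-exo-dig hydroxy-, alkoxy- and acyloxycyclisation of 1,6-enynes, together with enyne polycyclisations that end on a carboxylic acid; new here are the endocyclic 1,2-disubstituted alkene and the acrylic acid as terminator. Ring A closes 5-exo-dig (C4–C5) and lactone ring C closes 5-exo at C6 (O–C6), which with the bought ring B completes the 5-7-5 skeleton in one isomerisation. C5 is set by the C1–C2–C3 tether, which can reach only the β face of the alkene and so gives the cis ring fusion (H1 and H5 both α); C6 is set by the stereospecific anti addition, which puts oxygen on the α face, trans to the C7 side chain, a closure that the large C5=C6–C7–C8 torsion angle of a cycloheptene allows from a pseudo-equatorial side chain. Chemoselectivity requires that the alkyne meets only C5=C6: the acrylic C11=C13 bond is electron-poor, and C10 is kept as a ketone so that no nucleophilic C10=C14 alkene, itself 1,6-related to the alkyne, can compete. Exo rather than endo closure and attack at C6 rather than C5 are secured by the terminal alkyne and by the preference for a fused γ-lactone over a bridged δ-lactone.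

Step 8
Reactants: 14 10-oxo-14-norguaia-4(15),11(13)-dien-12,6α-olide
Product: 15 dehydrocostus lactone, guaia-4(15),10(14),11(13)-trien-12,6α-olide (1αH,5αH,6βH,7αH)
Conditions: Zn, CH2Br2, TiCl4, THF/CH2Cl2, 0 °C → rt
Reagents that add atoms: dibromomethane BrCBr
Why: In the Takai–Lombardo methylenation the non-basic gem-dimetallic reagent converts the enolisable C10 ketone into C10=C14 without epimerising C1 and leaves the lactone and its conjugated methylene alone.

Step 9
Reactants: 15 dehydrocostus lactone
Product: 16 3-epizaluzanin C, 3α-hydroxyguaia-4(15),10(14),11(13)-trien-12,6α-olide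
Conditions: SeO2 (0.5 equiv), t-BuOOH, CH2Cl2, 0 °C → rt
Reagents that add atoms: tert-butyl hydroperoxide CC(C)(C)OO; selenium dioxide O=[Se]=O
Why: Selenium dioxide allylic oxidation (ene reaction, then [2,3]-shift), a reaction with close precedent on this trienolide, should hydroxylate C3 of the C4=C15 unit from the convex α face of ring A, and the new centre is removed in step 10.

Step 10
Reactants: 16 3-epizaluzanin C
Product: 17 dehydrozaluzanin C, 3-oxoguaia-4(15),10(14),11(13)-trien-12,6α-olide
Conditions: Dess–Martin periodinane, CH2Cl2, 0 °C → rt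
Reagents that add atoms: none
Why: Dess–Martin oxidation of the secondary allylic alcohol gives the α-methylene cyclopentanone under neutral conditions that spare the two Michael acceptors.

Step 11
Reactants: 17 dehydrozaluzanin C
Product: 18 3-[(tert-butyldimethylsilyl)oxy]guaia-2,4(15),10(14),11(13)-tetraen-12,6α-olide
Conditions: TBSOTf, Et3N, CH2Cl2, −78 → 0 °C
Reagents that add atoms: tert-butyldimethylsilyl trifluoromethanesulfonate CC(C)(C)[Si](C)(C)OS(=O)(=O)C(F)(F)F
Why: Soft enolisation and O-silylation can occur only towards C2, the sole enolisable position of the ketone, and avoids strong base in the presence of the Michael acceptors.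

Step 12
Reactants: 18 3-[(tert-butyldimethylsilyl)oxy]guaia-2,4(15),10(14),11(13)-tetraen-12,6α-olide; 17 dehydrozaluzanin C
Product: 22 target dimer (2S,4'R; 2α-OH; C2–C4' bond β on ring A and α on ring A'; both halves 5αH,6βH,7αH, dienophile half also 1'αH), via trienone 19 (not isolated), via Diels–Alder adduct 20 (not isolated), via hydroperoxide 21 (not isolated)
Conditions: Pd(OAc)2 (1.1 equiv), 17 (2 equiv), MeCN, O2 (1 atm), rt → 40 °C; then Me2S
Reagents that add atoms: dioxygen O=O
Why: Saegusa oxidation of the silyl dienol ether unveils trienone 19, whose C2=C1–C10=C14 diene adds to the C4'=C15' enone of 17 in an ortho-regioselective, endo (C3'=O under the diene) Diels–Alder reaction on the convex α face of 17 and the β face of 19 (sets C4' and C2), after which the doubly activated tertiary C2–H of 20 is autoxidised with oxygen capture on the α face of ring A and the hydroperoxide is reduced, a one-pot sequence with close precedent for this diene and dienophile pair.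

**Compound list**

1 | tropone (cyclohepta-2,4,6-trien-1-one) | O=C1C=CC=CC=C1 | starting material
2 | (4-bromobut-1-yn-1-yl)trimethylsilane | C[Si](C)(C)C#CCCBr | starting material
3 | [4-(trimethylsilyl)but-3-yn-1-yl]magnesium bromide | C[Si](C)(C)C#CCC[Mg]Br | intermediate
4 | bromomagnesium trienolate of 5 (racemic) | C[Si](C)(C)C#CCCC1C=CC=CC=C1O[Mg]Br | intermediate
5 | rac-2-[4-(trimethylsilyl)but-3-yn-1-yl]cyclohepta-3,5-dien-1-one | C[Si](C)(C)C#CCCC1C=CC=CCC1=O | intermediate
6 | 2-[4-(trimethylsilyl)but-3-yn-1-yl]cyclohepta-2,4-dien-1-one | C[Si](C)(C)C#CCCC1=CC=CCCC1=O | intermediate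
7 | tert-butyldimethyl(prop-2-yn-1-yloxy)silane | C#CCO[Si](C)(C)C(C)(C)C | starting material
8 | {3-[(tert-butyldimethylsilyl)oxy]prop-1-en-2-yl}diisobutylaluminium | C=C(CO[Si](C)(C)C(C)(C)C)[Al](CC(C)C)CC(C)C | intermediate
9 | diisobutylaluminium dienolate of 10 (C10=C1, C5=C6; C7 set) | C[Si](C)(C)C#CCCC1=C(O[Al](CC(C)C)CC(C)C)CC[C@@H](C(=C)CO[Si](C)(C)C(C)(C)C)C=C1 | intermediate
10 | (2R,5R)-5-{3-[(tert-butyldimethylsilyl)oxy]prop-1-en-2-yl}-2-[4-(trimethylsilyl)but-3-yn-1-yl]cyclohept-3-en-1-one | C[Si](C)(C)C#CCC[C@@H]1C=C[C@H](C(=C)CO[Si](C)(C)C(C)(C)C)CCC1=O | intermediate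
11 | (2R,5R)-2-(but-3-yn-1-yl)-5-(3-hydroxyprop-1-en-2-yl)cyclohept-3-en-1-one | C#CCC[C@@H]1C=C[C@H](C(=C)CO)CCC1=O | intermediate
12 | 2-[(1R,4R)-4-(but-3-yn-1-yl)-5-oxocyclohept-2-en-1-yl]prop-2-enal | C#CCC[C@@H]1C=C[C@H](C(=C)C=O)CCC1=O | intermediate
13 | 2-[(1R,4R)-4-(but-3-yn-1-yl)-5-oxocyclohept-2-en-1-yl]prop-2-enoic acid | C#CCC[C@@H]1C=C[C@H](C(=C)C(=O)O)CCC1=O | intermediate
14 | 10-oxo-14-norguaia-4(15),11(13)-dien-12,6α-olide (1αH,5αH,6βH,7αH) | C=C1CC[C@H]2C(=O)CC[C@H]3C(=C)C(=O)O[C@@H]3[C@H]21 | intermediate
15 | dehydrocostus lactone | C=C1CC[C@H]2C(=C)CC[C@H]3C(=C)C(=O)O[C@@H]3[C@H]21 | intermediate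
16 | 3-epizaluzanin C (3α-OH, 3R) | C=C1[C@H](O)C[C@H]2C(=C)CC[C@H]3C(=C)C(=O)O[C@@H]3[C@H]21 | intermediate
17 | dehydrozaluzanin C | C=C1C(=O)C[C@H]2C(=C)CC[C@H]3C(=C)C(=O)O[C@@H]3[C@H]21 | intermediate
18 | 3-[(tert-butyldimethylsilyl)oxy]guaia-2,4(15),10(14),11(13)-tetraen-12,6α-olide | C=C1C(O[Si](C)(C)C(C)(C)C)=C[C@H]2C(=C)CC[C@H]3C(=C)C(=O)O[C@@H]3[C@H]21 | intermediate
19 | 3-oxoguaia-1,4(15),10(14),11(13)-tetraen-12,6α-olide (trienone) | C=C1C(=O)C=C2C(=C)CC[C@H]3C(=C)C(=O)O[C@@H]3[C@H]21 | intermediate
20 | Diels–Alder adduct, 2-deoxy-22 (2αH) | C=C1C(=O)[C@@H]2C3=C(CC[C@H]4C(=C)C(=O)O[C@@H]4[C@@H]13)CC[C@]21C(=O)C[C@H]2C(=C)CC[C@H]3C(=C)C(=O)O[C@@H]3[C@H]21 | intermediate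
21 | 2α-hydroperoxide of 20 | C=C1C(=O)[C@]2(OO)C3=C(CC[C@H]4C(=C)C(=O)O[C@@H]4[C@@H]13)CC[C@]21C(=O)C[C@H]2C(=C)CC[C@H]3C(=C)C(=O)O[C@@H]3[C@H]21 | intermediate
22 | target CNP0269880.2 | C=C1C(=O)[C@]2(O)C3=C(CC[C@H]4C(=C)C(=O)O[C@@H]4[C@@H]13)CC[C@]21C(=O)C[C@H]2C(=C)CC[C@H]3C(=C)C(=O)O[C@@H]3[C@H]21 | target

Total step count: 12. Longest linear sequence: 12 (compound 17 enters step 12 twice, once as 18).

**Steps most likely to fail**

**Step 3.**
- What may go wrong: the copper catalyst may transfer the alkenyl group with poor facial selectivity, or in the 1,4- or 1,2-sense. The alane may lose silanolate before transfer. The quench may protonate the dienolate at C6 or from the wrong face.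
- Fallback: it sets out from 6 and uses the known copper-catalysed 1,6-addition of Grignard reagents to cyclic 2,4-dienones, followed by a classical resolution. [(2-Bromoprop-2-en-1-yl)oxy](tert-butyl)dimethylsilane and Mg give the Grignard reagent F1. With CuBr·SMe2 (10 mol %) in THF at −40 °C this adds to 6 to give the racemic magnesium dienolate F2, and acetic acid at −78 °C gives the racemic cis-ketone F3.
- The operations of steps 4 to 6 then give the racemic alcohol F4, the racemic enal F5 and the racemic acid F6. Crystallisation with 1-phenylethylamine gives the less soluble ammonium salt F7 (the amine enantiomer is chosen by trial). Dilute HCl brings the route back at 13.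

**Step 7.**
- What may go wrong: the carboxyl group may fail to reach the α face of C6. The cyclopropyl gold carbene would then drain into skeletal rearrangement to dienes or into proton loss, or the alkyne may simply be hydrated.
- Fallback: it sets out from 13 and separates carbon–carbon bond formation from lactone closure. Me3SiCHN2 gives the methyl ester F8. The known intermolecular gold-catalysed hydroxycyclisation of 1,6-enynes (same catalyst, wet acetone, water as the external nucleophile, anti addition) gives the 6α-hydroxy ester F9.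
- Catalytic TsOH in toluene then closes the trans-lactone at the acyl carbon, and the route comes back at 14.

**Step 12.**
- What may go wrong: the trienone may dimerise with itself. The cycloaddition may proceed with poor face pairing or poor endo selectivity. Oxygen may be captured at C10 instead of C2, or on the β face.
- Fallback: it sets out from 18 and runs the three events apart. PhSeCl in CH2Cl2 at −78 °C gives the 2α-phenylselanyl ketone F10. One equivalent of m-CPBA at −78 °C gives the selenoxide F11, whose syn elimination across H1α on warming releases 19 in the presence of excess 17.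
- Adduct 20 is isolated and freed from its diastereomers. The known base-catalysed aerobic α-hydroxylation of tertiary α-C–H ketones (Cs2CO3 cat., O2, P(OEt)3, DMSO) then acts on the most acidic position, C2, and the route comes back at 22.

**Further compounds**

F1 | step 3 | {3-[(tert-butyldimethylsilyl)oxy]prop-1-en-2-yl}magnesium bromide | C=C(CO[Si](C)(C)C(C)(C)C)[Mg]Br
F2 | step 3 | racemic bromomagnesium dienolate | C[Si](C)(C)C#CCCC1=C(O[Mg]Br)CC[C@@H](C(=C)CO[Si](C)(C)C(C)(C)C)C=C1.C[Si](C)(C)C#CCCC1=C(O[Mg]Br)CC[C@H](C(=C)CO[Si](C)(C)C(C)(C)C)C=C1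
F3 | step 3 | rac-10 (cis) | C[Si](C)(C)C#CCC[C@@H]1C=C[C@H](C(=C)CO[Si](C)(C)C(C)(C)C)CCC1=O.C[Si](C)(C)C#CCC[C@H]1C=C[C@@H](C(=C)CO[Si](C)(C)C(C)(C)C)CCC1=O
F4 | step 3 | rac-11 (cis) | C#CCC[C@@H]1C=C[C@H](C(=C)CO)CCC1=O.C#CCC[C@H]1C=C[C@@H](C(=C)CO)CCC1=O
F5 | step 3 | rac-12 (cis) | C#CCC[C@@H]1C=C[C@H](C(=C)C=O)CCC1=O.C#CCC[C@H]1C=C[C@@H](C(=C)C=O)CCC1=O
F6 | step 3 | rac-13 (cis) | C#CCC[C@@H]1C=C[C@H](C(=C)C(=O)O)CCC1=O.C#CCC[C@H]1C=C[C@@H](C(=C)C(=O)O)CCC1=O
F7 | step 3 | 1-phenylethylammonium salt of 13 (hand of the amine not drawn) | C#CCC[C@@H]1C=C[C@H](C(=C)C(=O)[O-])CCC1=O.CC([NH3+])c1ccccc1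
F8 | step 7 | methyl 2-[(1R,4R)-4-(but-3-yn-1-yl)-5-oxocyclohept-2-en-1-yl]prop-2-enoate | C#CCC[C@@H]1C=C[C@H](C(=C)C(=O)OC)CCC1=O
F9 | step 7 | methyl 6α-hydroxy-10-oxo-14-norguaia-4(15),11(13)-dien-12-oate (1αH,5αH,7αH) | C=C1CC[C@H]2C(=O)CC[C@@H](C(=C)C(=O)OC)[C@H](O)[C@H]21
F10 | step 12 | 2α-(phenylselanyl)dehydrozaluzanin C | C=C1C(=O)[C@H]([Se]c2ccccc2)[C@H]2C(=C)CC[C@H]3C(=C)C(=O)O[C@@H]3[C@H]21
F11 | step 12 | selenoxide of F10 | C=C1C(=O)[C@H]([Se](=O)c2ccccc2)[C@H]2C(=C)CC[C@H]3C(=C)C(=O)O[C@@H]3[C@H]21
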